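**Retrosynthetic overview**

1. Target ⇒ acylation at O‑6 of 8α,9α‑epoxy diol 13 ⇒ OH‑directed epoxidation of diol 11 (epoxide made after both carbocycles).
2. Diol 11 ⇒ directed anti‑reduction of the 4β‑hydroxy‑6‑ketone ⇒ i‑Pr organocerium addition to a bicyclo[5.3.0] 1,3‑diketone (C4 set anti to the angular methyl, C5 by equilibration).
3. 1,3‑Diketone ⇒ key step: enantioselective, symmetry‑breaking homoenolate conjugate addition/Dieckmann cyclopentannulation of achiral 3,6‑dimethylcyclohepta‑2,6‑dienone (sets C1; five‑membered ring formed second).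
4. Dienone ⇒ hydrogenation and double β‑elimination of the meso oxabicycle from a dearomative [4+3] cycloaddition of 2,5‑dimethylfuran with an oxyallyl cation (seven‑membered ring formed first).

Assumptions: daucane numbering is used (C1 = angular‑methyl carbon, C4 = C(OH)iPr, C5 = ring‑fusion CH, C6 = ester carbon, C8/C9 = epoxide). Compounds 2, 6, 8, 12 and 14 are purchased. The ligand antipode in step 4 is chosen to give (3aS)‑7. CIP labels were derived by hand from the SMILES; the SMILES are authoritative.

**Step 1**
Reactants: 1 (2,5‑dimethylfuran), 2 (1,1,3‑trichloroacetone)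
Product: 3, meso‑(1R,5S)‑1,5‑dimethyl‑8‑oxabicyclo[3.2.1]oct‑6‑en‑3‑one
Conditions: Et3N, CF3CH2OH, 0 °C→rt; then Zn–Cu, NH4Cl, MeOH, rt (one pot, two stages)
Reagents that add atoms: 1,1,3‑trichloroacetone, ClCC(=O)C(Cl)Cl (supplies the C3O unit; chlorines are removed)
Why: Föhlisch‑type oxyallyl‑cation [4+3] cycloaddition across C2/C5 of the furan breaks its aromaticity, and Zn–Cu removes the α‑chlorines; the bridge can only be cis, so one meso adduct forms.

**Step 2**
Reactants: 3
Product: 4, meso‑(1R,5S)‑1,5‑dimethyl‑8‑oxabicyclo[3.2.1]octan‑3‑one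
Conditions: H2 (1 atm), 10% Pd/C, EtOAc, rt
Reagents that add atoms: none
Why: Catalytic hydrogenation of the strained disubstituted alkene; the ketone and bridging ether are inert and no stereocentre changes.

**Step 3**
Reactants: 4
Product: 5, 3,6‑dimethylcyclohepta‑2,6‑dien‑1‑one (achiral, C2v‑symmetric)
Conditions: TsOH·H2O (0.2 equiv), PhMe, 90 °C, Dean–Stark
Reagents that add atoms: none
Why: Acid‑mediated double β‑elimination (both C–O bonds are tertiary and β to the ketone) opens the oxa‑bridge to the cross‑conjugated dienone, whose two β‑methyl enone termini are equivalent, so the next step has no regiochemical ambiguity.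

**Step 4 (key step)**
Reactants: 5, 6 ((1‑ethoxycyclopropoxy)trimethylsilane)
Product: 7, (3aS)‑3a,6‑dimethyl‑2,3,3a,4,5,8a‑hexahydroazulene‑1,8‑dione (C3a = daucane C1; exists mainly as the 8‑hydroxy enol, so C8a is not a fixed stereocentre)
Conditions: 6 (2 equiv), ZnCl2, Et2O, rt → Zn(CH2CH2CO2Et)2·2TMSCl; add 5, Cu(OTf)2 (5 mol%), chiral NHC or phosphoramidite ligand (10 mol%), Et2O, −30→0 °C; then KOtBu, THF, 0 °C→rt; AcOH
Reagents that add atoms: (1‑ethoxycyclopropoxy)trimethylsilane, CCOC1(O[Si](C)(C)C)CC1 (supplies CH2CH2C=O; EtO and TMS are lost)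
Why: Proposed new method: a Cu/chiral‑ligand‑controlled conjugate addition of the Nakamura–Kuwajima zinc homoenolate to one of the two equivalent enone termini breaks the symmetry and creates the C1 quaternary stereocentre, and the C5 enolate (freed from its TMS ether by KOtBu) then closes the five‑membered ring by Dieckmann acylation, driven by β‑diketonate formation; the closest known reactions are the racemic Cu/TMSCl‑promoted homoenolate conjugate addition and Cu‑catalysed asymmetric conjugate addition of dialkylzincs to β‑methyl cyclic enones, not yet combined for this reagent and substrate.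

**Step 5**
Reactants: 7, 8 (isopropylmagnesium chloride)
Product: 9, (3R,3aR,8aS)‑3‑hydroxy‑6,8a‑dimethyl‑3‑(propan‑2‑yl)‑2,3,3a,7,8,8a‑hexahydroazulen‑4(1H)‑one (4β‑hydroxy‑5αH‑dauc‑7‑en‑6‑one; trans‑fused, OH cis to the angular methyl)
Conditions: TESOTf (1.05 equiv), Et3N, CH2Cl2, 0 °C; then i‑PrMgCl/CeCl3, THF, −78 °C; then TBAF/AcOH, THF, 0 °C
Reagents that add atoms: isopropylmagnesium chloride, CC(C)[Mg]Cl
Why: Stork–Danheiser‑type 1,2‑addition of an organocerium to the vinylogous silyl ester: the diketone should silylate on the seven‑ring oxygen (enol C=C exo to the cyclopentanone), leaving only the C4 carbonyl, which is attacked anti to the pseudo‑axial angular methyl to give 4β‑OH/4α‑iPr; buffered fluoride then unmasks the 6‑ketone and the epimerisable C5 is expected to settle as the trans‑fused epimer (C6 cis to OH and H‑bonded, trans to iPr).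

**Step 6**
Reactants: 9
Product: 10, (3R,3aR,8aR)‑3‑hydroxy‑6,8a‑dimethyl‑3‑(propan‑2‑yl)‑2,3,3a,5,8,8a‑hexahydroazulen‑4(1H)‑one (4β‑hydroxy‑5αH‑dauc‑8‑en‑6‑one)
Conditions: TMSOTf (2.5 equiv), Et3N, CH2Cl2, 0 °C; then TBAF, THF, −78 °C, AcOH quench
Reagents that add atoms: none
Why: Deconjugative isomerisation (Ringold type): soft enolisation gives the extended silyl dienol ether (the hindered C5–H is not removed, and transient silylation of the 4‑OH blocks retro‑aldol), and the fluoride‑generated dienolate is protonated kinetically at C7 to give the β,γ‑enone; C1 and C4 are untouched.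

**Step 7**
Reactants: 10
Product: 11, (3R,3aS,4S,8aR)‑6,8a‑dimethyl‑3‑(propan‑2‑yl)‑1,2,3,3a,4,5,8,8a‑octahydroazulene‑3,4‑diol
Conditions: Me4NBH(OAc)3, MeCN/AcOH (1:1), −20 °C
Reagents that add atoms: none
Why: Evans–Saksena directed reduction: the boron bound to the 4β‑oxygen delivers hydride to the β‑face of the C6 ketone, giving the anti‑1,3‑diol (6α‑OH) and fixing C5; the acidic medium avoids retro‑aldol and reconjugation.

**Step 8**
Reactants: 11, 12 (tert‑butyl hydroperoxide)
Product: 13, (1R,4R,5S,6S,8R,9S)‑8,9‑epoxydaucane‑4,6‑diol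
Conditions: VO(acac)2 (5 mol%), t‑BuOOH, CH2Cl2, 0 °C→rt
Reagents that add atoms: tert‑butyl hydroperoxide, CC(C)(C)OO (adds O)
Why: Vanadium‑catalysed hydroxyl‑directed epoxidation: the homoallylic 6α‑OH delivers oxygen to the α‑face of the C8=C9 alkene, which is also the face away from the β angular methyl, setting C8 and C9.

**Step 9**
Reactants: 13, 14 (4‑acetoxybenzoyl chloride)
Product: 15, target
Conditions: 14, DMAP, Et3N, CH2Cl2, 0 °C→rt; then pyrrolidine, rt, 30 min (one pot)
Reagents that add atoms: 4‑acetoxybenzoyl chloride, CC(=O)Oc1ccc(cc1)C(Cl)=O (the acetyl group is removed)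
Why: DMAP‑catalysed acylation of the secondary 6‑OH (the tertiary 4‑OH does not react), followed by chemoselective aminolysis of the much more labile aryl acetate; the hindered benzoate, epoxide and tertiary alcohol survive the mild amine.

**Compound list**

1 | 2,5‑dimethylfuran | Cc1ccc(C)o1 | starting material
2 | 1,1,3‑trichloroacetone | ClCC(=O)C(Cl)Cl | starting material
3 | meso‑(1R,5S)‑1,5‑dimethyl‑8‑oxabicyclo[3.2.1]oct‑6‑en‑3‑one | O=C1C[C@]2(C)C=C[C@](C)(C1)O2 | intermediate
4 | meso‑(1R,5S)‑1,5‑dimethyl‑8‑oxabicyclo[3.2.1]octan‑3‑one | O=C1C[C@]2(C)CC[C@](C)(C1)O2 | intermediate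
5 | 3,6‑dimethylcyclohepta‑2,6‑dien‑1‑one | CC1=CC(=O)C=C(C)CC1 | intermediate
6 | (1‑ethoxycyclopropoxy)trimethylsilane | CCOC1(O[Si](C)(C)C)CC1 | starting material
7 | (3aS)‑3a,6‑dimethyl‑2,3,3a,4,5,8a‑hexahydroazulene‑1,8‑dione | O=C1CC[C@]2(C)CCC(C)=CC(=O)C12 | intermediate
8 | isopropylmagnesium chloride | CC(C)[Mg]Cl | starting material
9 | 4β‑hydroxy‑5αH‑dauc‑7‑en‑6‑one | CC(C)[C@]1(O)CC[C@]2(C)CCC(C)=CC(=O)[C@H]21 | intermediate
10 | 4β‑hydroxy‑5αH‑dauc‑8‑en‑6‑one | CC(C)[C@]1(O)CC[C@]2(C)CC=C(C)CC(=O)[C@H]21 | intermediate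
11 | (3R,3aS,4S,8aR)‑6,8a‑dimethyl‑3‑(propan‑2‑yl)‑1,2,3,3a,4,5,8,8a‑octahydroazulene‑3,4‑diol | CC(C)[C@]1(O)CC[C@]2(C)CC=C(C)C[C@H](O)[C@H]21 | intermediate
12 | tert‑butyl hydroperoxide | CC(C)(C)OO | starting material
13 | (1R,4R,5S,6S,8R,9S)‑8,9‑epoxydaucane‑4,6‑diol | CC(C)[C@]1(O)CC[C@]2(C)C[C@@H]3O[C@]3(C)C[C@H](O)[C@H]21 | intermediate
14 | 4‑acetoxybenzoyl chloride | CC(=O)Oc1ccc(cc1)C(Cl)=O | starting material
15 | target | CC(C)[C@]1(O)CC[C@]2(C)C[C@@H]3O[C@]3(C)C[C@H](OC(=O)c3ccc(O)cc3)[C@H]21 | target

**Totals**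

Total steps: 9. Longest linear sequence: 9 (fully linear; all other inputs are purchased).

**Steps most likely to fail, with fallbacks**

1. Step 4 (yield and ee of forming a quaternary centre with a chelated zinc homoenolate on a hindered dienone). Fallback: switch the nucleophile class to a Grignard homoenolate equivalent, 2‑(1,3‑dioxolan‑2‑yl)ethylmagnesium bromide, under established Cu/NHC asymmetric conjugate addition to β‑methyl cyclic enones. The ring is then closed by acetal unmasking and aldol cyclisation, and the secondary carbinol is oxidised to the same diketone 7 (two extra steps).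

2. Step 5 (which carbonyl of the diketone is attacked, enolisation by the organometallic, and whether C5 equilibrates to the trans‑fused ketol). Fallback: bring the isopropyl ketone in with the nucleophile instead. Use the ketone homoenolate from 1‑isopropylcyclopropanol in step 4 and form the C4–C5 bond by a Lewis‑acid intramolecular aldol of the silyl enol ether, then equilibrate C5. The cost is that C4 is then set in the aldol rather than by addition anti to the angular methyl, which I expect to be less reliable.

3. Step 6 (incomplete deconjugation, exocyclic‑methylene isomer, or retro‑aldol). Fallback: put the C8=C9 alkene in place before the annulation. Open the unsaturated oxabicycle 3 (ketone reduced and protected) by reductive SN2′ ring opening with DIBAL/Ni, which gives the trisubstituted alkene directly. Reoxidise and dehydrate to the unsymmetrical 3,6‑dimethylcyclohepta‑2,5‑dienone and run step 4 on that, with facial rather than symmetry‑breaking selectivity.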